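The ratio of west's to north's early rate of making target reads 1.09, although west holds twice the starting material, so in these two runs the rate does not follow starting material in proportion. North is the flask asked about.

| flask | starting material | second substrate | free enzyme | remark |
|---|---|---|---|---|
| north | 0.10 M | 0.18 M | 10 µM | the very flask that is asked about, followed so far |
| west | 0.20 M | 0.18 M | 10 µM | run made earlier |
| flask | 0.10 M | 0.180 M | 10 µM |  |

| run | time / s | target / % | starting material / % |
|---|---|---|---|
| north | 10.0 | 20.4 | 78.8 |
| north | 20.0 | 35.9 | 62.9 |
| north | 40.0 | 60.7 | 38.7 |
| north | 80.0 | 88.3 | 12.0 |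
| west | 10.0 | 11.1 | 90.1 |
| west | 20.0 | 18.2 | 81.2 |
| west | 40.0 | 30.6 | 70.0 |
| west | 60.0 | 41.0 | 59.4 |
| west | 120 | 54.1 | 46.2 |

(each reading ± 0.5 percentage points)

- factor on the rate of making target when 30% of the starting material are converted if second substrate is charged twice over
- factor on the rate when 30% of the starting material are converted if free enzyme is charged at 50 µM instead

West slows with 46.2% of its starting material still present at 120 s. Its mean rate is 0.00114 M s⁻¹ from 20.0 s to 60.0 s, at a mean target of 0.0592 M. From 60.0 s to 120 s it is 4.37 × 10⁻⁴ M s⁻¹, at 0.0951 M.

My reckoning supposes that each turnover carries a fixed chance of killing the catalyst, so surviving catalyst falls in a straight line with target made. The line through these rates reaches zero at the capacity, the target a catalyst charge can make, 0.117 M. Over the charge, this is a turnover number of 11700.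

At 30% conversion the flask has made 0.0300 M of target, so 74.4% of its catalyst survives. If capacity grows with the charge, 94.9% survives at 50 µM, and the factor is 6.37.

My reckoning takes survivors as unchanged by doubled second substrate at equal conversion. West's rate per surviving catalyst is 0.00245 M s⁻¹ in the first interval and 0.00230 M s⁻¹ later, as second substrate falls from 0.169 M to 0.121 M. That reads as an order of 0.191, which gives a factor of 1.16. This order is the weak link: it is read from two rates, and the readings scatter by 0.5 percentage points.

The forecast, holding that “Death goes with turnover”, gave 1.7 (1.4 to 1.95) for second substrate, higher than my figure, and 6.3 (5.5 to 7.3) for free enzyme.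

The simulation gives 1.16 and 6.21.

    starting material + free enzyme ⇌ first complex (K = 115 M⁻¹, k = 53200 M⁻¹ s⁻¹)
    second substrate + loaded enzyme ⇌ second complex (K = 13.0 M⁻¹, k = 1.13 × 10⁵ M⁻¹ s⁻¹)
    first complex → loaded enzyme + first product (k = 1030 s⁻¹)
    second complex → free enzyme + target (k = 452 s⁻¹)
    second complex → spent catalyst (k = 0.0349 s⁻¹)

In the flask, spent catalyst stands at 77.2% after 3.00 min, when the starting material has become target, so the capacity reforges to 0.130 M, above the 0.117 M read from west. At 0.262 min, when 30% is converted, this capacity leaves 76.8% of the catalyst surviving. At 50 µM of free enzyme, that capacity scaled with the charge leaves 95.4% surviving, and the factor on the rate is 6.21. The flask's apparent order in second substrate at 30% conversion stands at 0.30, above the 0.191 read from west. The largest single effect on that order is the backward run from second complex to second substrate + loaded enzyme: the run without it lowers the order to 0.020.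

The data are calculated for substances that don't exist, and the scatter is random.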